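**Retrosynthetic overview**
1. Target 23 ⇐ silyl ether 22 ⇐ 6-exo bromoetherification of bromohydrin 21 (C11–OH onto C7 of the E-6,7-alkene). The oxane is the only ring and is closed last.
2. 21 ⇐ (10R)-epoxide 20 (bromide opening at C10) ⇐ (10S)-alcohol 17 ⇐ CBS reduction of α-silyloxy ketone 16.
3. 16 ⇐ dienone 15 ⇐ intermolecular aldol (C8–C9 bond) between enal 9 (C1–C8) and the lithium enolate of ketone 11 (C9–C11), then dehydration and 1,4-reduction.
4. 9 ⇐ aldehyde 7 (E-selective Wittig) ⇐ (S)-linalool 4 ⇐ geraniol 1 (Sharpless epoxidation fixes C3).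

Assumption: locants C1–C11 in the text are the nerolidol-type locants of the target (C1=C2 vinyl, C3 carbinol, C6 and C10 the CHBr carbons, C7 and C11 the ether carbons), and Li2NiBr4 is used as a stock solution in THF.

**Step 1**
Reactants: 1 geraniol, (2E)-3,7-dimethylocta-2,6-dien-1-ol
Product: 2 [(2S,3S)-3-methyl-3-(4-methylpent-3-en-1-yl)oxiran-2-yl]methanol
Conditions: Ti(OiPr)4 (5 mol %), L-(+)-diethyl tartrate (6 mol %), t-BuOOH, 4 Å MS, CH2Cl2, −20 °C
Reagents that add atoms: tert-butyl hydroperoxide CC(C)(C)OO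
Why: Sharpless asymmetric epoxidation of the allylic alcohol with L-(+)-tartrate delivers oxygen to the face that gives the (2S,3S)-epoxide (its C3 becomes C3 of the target), and the isolated 6,7-alkene does not react.

**Step 2**
Reactants: 2 [(2S,3S)-3-methyl-3-(4-methylpent-3-en-1-yl)oxiran-2-yl]methanol
Product: 3 (2R,3S)-2-(iodomethyl)-3-methyl-3-(4-methylpent-3-en-1-yl)oxirane
Conditions: PPh3, I2, imidazole, Et2O/MeCN, 0 °C
Reagents that add atoms: iodine II
Why: Appel-type iodination of the primary alcohol through its alkoxyphosphonium salt leaves both epoxide centres untouched (the C2 descriptor changes only through CIP priorities).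

**Step 3**
Reactants: 3 (2R,3S)-2-(iodomethyl)-3-methyl-3-(4-methylpent-3-en-1-yl)oxirane
Product: 4 (S)-linalool, (3S)-3,7-dimethylocta-1,6-dien-3-ol
Conditions: Zn dust, AcOH, EtOH, 0 °C to rt
Reagents that add atoms: none
Why: Zinc insertion into the C–I bond and reductive β-elimination opens the epoxide to the vinyl carbinol, with the C3–O bond, and so the (S) centre, retained.

**Step 4**
Reactants: 4 (S)-linalool
Product: 5 triethyl{[(3S)-3,7-dimethylocta-1,6-dien-3-yl]oxy}silane
Conditions: Et3SiOTf, 2,6-lutidine, CH2Cl2, −78 to 0 °C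
Reagents that add atoms: triethylsilyl trifluoromethanesulfonate CC[Si](CC)(CC)OS(=O)(=O)C(F)(F)F
Why: Silylation with the silyl triflate protects the hindered tertiary alcohol so it cannot quench the enolate or compete as a nucleophile in the later bromoetherification.

**Step 5**
Reactants: 5 triethyl{[(3S)-3,7-dimethylocta-1,6-dien-3-yl]oxy}silane
Product: 6 (6S)-2,6-dimethyl-6-[(triethylsilyl)oxy]oct-7-ene-2,3-diol (both C3 epimers)
Conditions: OsO4 (2 mol %), NMO, acetone/H2O, 0 °C
Reagents that add atoms: N-methylmorpholine N-oxide C[N+]1([O-])CCOCC1; water O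
Why: Upjohn dihydroxylation is chemoselective for the electron-rich trisubstituted alkene over the hindered vinyl group, and the new carbinol centre is destroyed in the next step.

**Step 6**
Reactants: 6 (6S)-2,6-dimethyl-6-[(triethylsilyl)oxy]oct-7-ene-2,3-diol
Product: 7 (4S)-4-methyl-4-[(triethylsilyl)oxy]hex-5-enal
Conditions: NaIO4, THF/H2O (pH 7), 0 °C to rt
Reagents that add atoms: none
Why: Neutral periodate glycol cleavage removes the isopropylidene carbons as acetone and leaves the C1–C6 aldehyde with its stereocentre untouched.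

**Step 7**
Reactants: 7 (4S)-4-methyl-4-[(triethylsilyl)oxy]hex-5-enal; 8 2-(triphenylphosphoranylidene)propanal
Product: 9 (2E,6S)-2,6-dimethyl-6-[(triethylsilyl)oxy]octa-2,7-dienal
Conditions: toluene, 90 °C
Reagents that add atoms: none
Why: Wittig olefination with the stabilised formyl ylide gives the thermodynamically preferred (E)-2-methyl-2-enal, which fixes the E geometry of the future C6=C7 bond.

**Step 8**
Reactants: 10 3-hydroxy-3-methylbutan-2-one
Product: 11 3-methyl-3-[(trimethylsilyl)oxy]butan-2-one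
Conditions: Me3SiCl, imidazole, DMF, rt
Reagents that add atoms: chlorotrimethylsilane C[Si](C)(C)Cl
Why: Silylation of the tertiary hydroxyl gives a methyl ketone with a single enolisable position and no acidic OH.

**Step 9**
Reactants: 9 (2E,6S)-2,6-dimethyl-6-[(triethylsilyl)oxy]octa-2,7-dienal; 11 3-methyl-3-[(trimethylsilyl)oxy]butan-2-one
Product: 13 (6E,10S)-5-hydroxy-2,6,10-trimethyl-10-[(triethylsilyl)oxy]-2-[(trimethylsilyl)oxy]dodeca-6,11-dien-3-one (both C5 epimers), via lithium enolate 12 (not isolated)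
Conditions: LDA, THF, −78 °C; then 9, −78 °C; H2O quench
Reagents that add atoms: none
Why: Directed aldol addition of the regiodefined kinetic lithium enolate (the other α-carbon is quaternary) in 1,2-fashion to the non-enolisable enal forges the C8–C9 bond that joins the C1–C8 and C9–C11 fragments, and the new carbinol centre is removed by the following dehydration.

**Step 10**
Reactants: 13 (6E,10S)-5-hydroxy-2,6,10-trimethyl-10-[(triethylsilyl)oxy]-2-[(trimethylsilyl)oxy]dodeca-6,11-dien-3-one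
Product: 15 (4E,6E,10S)-2,6,10-trimethyl-10-[(triethylsilyl)oxy]-2-[(trimethylsilyl)oxy]dodeca-4,6,11-trien-3-one, via allylic mesylate 14 (not isolated)
Conditions: MsCl, Et3N, CH2Cl2, 0 °C; then DBU, rt
Reagents that add atoms: none
Why: Mesylation and E1cB elimination through the ketone enolate complete the aldol condensation and give the conjugated dienone with the thermodynamically preferred trans enone, the C6=C7 geometry being unchanged.

**Step 11**
Reactants: 15 (4E,6E,10S)-2,6,10-trimethyl-10-[(triethylsilyl)oxy]-2-[(trimethylsilyl)oxy]dodeca-4,6,11-trien-3-one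
Product: 16 (6E,10S)-2,6,10-trimethyl-10-[(triethylsilyl)oxy]-2-[(trimethylsilyl)oxy]dodeca-6,11-dien-3-one
Conditions: [(Ph3P)CuH]6 (0.4 equiv), H2O (5 equiv), benzene/THF, rt
Reagents that add atoms: none
Why: Stryker conjugate reduction delivers hydride to the enone β-carbon (C8) and water protonates the copper enolate, so only the C8=C9 bond is saturated while the isolated alkenes, the ketone and both silyl ethers survive.

**Step 12**
Reactants: 16 (6E,10S)-2,6,10-trimethyl-10-[(triethylsilyl)oxy]-2-[(trimethylsilyl)oxy]dodeca-6,11-dien-3-one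
Product: 17 (3S,6E,10S)-2,6,10-trimethyl-10-[(triethylsilyl)oxy]-2-[(trimethylsilyl)oxy]dodeca-6,11-dien-3-ol
Conditions: (R)-1-methyl-3,3-diphenyl-tetrahydro-1H,3H-pyrrolo[1,2-c][1,3,2]oxazaborole ((R)-Me-CBS, 0.3 equiv), catecholborane, toluene, −78 to −40 °C; MeOH, then aqueous work-up
Reagents that add atoms: none
Why: Corey–Bakshi–Shibata reduction with the bulky C(CH3)2OSiMe3 group as the large substituent gives the (S)-carbinol at the future C10 from the (R)-catalyst, and catecholborane avoids hydroboration of the alkenes.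

**Step 13**
Reactants: 17 (3S,6E,10S)-2,6,10-trimethyl-10-[(triethylsilyl)oxy]-2-[(trimethylsilyl)oxy]dodeca-6,11-dien-3-ol
Product: 20 triethyl{[(3S,6E)-9-[(2R)-3,3-dimethyloxiran-2-yl]-3,7-dimethylnona-1,6-dien-3-yl]oxy}silane, via secondary mesylate 18 (not isolated), via hydroxy mesylate 19 (not isolated)
Conditions: MsCl, Et3N, CH2Cl2, 0 °C; concentrate; K2CO3, MeOH, rt
Reagents that add atoms: none
Why: Mesylation of the secondary alcohol, methanolysis of the tertiary trimethylsilyl ether and intramolecular Williamson displacement give the epoxide with inversion at C10 (10S to 10R), while the tertiary triethylsilyl ether survives.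

**Step 14**
Reactants: 20 triethyl{[(3S,6E)-9-[(2R)-3,3-dimethyloxiran-2-yl]-3,7-dimethylnona-1,6-dien-3-yl]oxy}silane
Product: 21 (3S,6E,10S)-3-bromo-2,6,10-trimethyl-10-[(triethylsilyl)oxy]dodeca-6,11-dien-2-ol
Conditions: Li2NiBr4 (0.4 M in THF, 2 equiv), THF, 0 °C to rt; H2O
Reagents that add atoms: dilithium tetrabromonickelate Li2NiBr4 [Li+].[Li+].[Ni+2].[Br-].[Br-].[Br-].[Br-]
Why: Epoxide opening by soft nucleophilic bromide under essentially neutral conditions is an SN2 attack at the less substituted carbon C10 with inversion (10R to 10S), giving the secondary bromide next to the free tertiary C11 alcohol.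

**Step 15**
Reactants: 21 (3S,6E,10S)-3-bromo-2,6,10-trimethyl-10-[(triethylsilyl)oxy]dodeca-6,11-dien-2-ol
Product: 22 triethyl{[(3S,6R)-6-bromo-6-[(2S,5S)-5-bromo-2,6,6-trimethyloxan-2-yl]-3-methylhex-1-en-3-yl]oxy}silane
Conditions: NBS (1.1 equiv), CH2Cl2, −20 to 0 °C, dark; chromatographic separation of diastereomers
Reagents that add atoms: N-bromosuccinimide O=C1CCC(=O)N1Br
Why: In this 6-exo bromoetherification the C11 hydroxyl opens the bromiranium ion of the E-6,7-alkene at its tertiary carbon C7 anti to bromine, which fixes the C6/C7 relative configuration; the alkene face is only weakly biased by C10 (about 1:1 expected), so 22 is separated from the diastereomer formed on the other face.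

**Step 16**
Reactants: 22 triethyl{[(3S,6R)-6-bromo-6-[(2S,5S)-5-bromo-2,6,6-trimethyloxan-2-yl]-3-methylhex-1-en-3-yl]oxy}silane
Product: 23 (3S,6R)-6-bromo-6-[(2S,5S)-5-bromo-2,6,6-trimethyloxan-2-yl]-3-methylhex-1-en-3-ol
Conditions: HF·pyridine, pyridine, THF, 0 °C to rt
Reagents that add atoms: none
Why: Buffered fluoride desilylation frees the tertiary allylic alcohol without base-induced elimination of the secondary bromides or acid ionisation of the allylic carbinol.

**Compound list**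
1 | geraniol, (2E)-3,7-dimethylocta-2,6-dien-1-ol | CC(C)=CCC/C(C)=C/CO | starting material
2 | [(2S,3S)-3-methyl-3-(4-methylpent-3-en-1-yl)oxiran-2-yl]methanol | OC[C@@H]1O[C@@]1(C)CCC=C(C)C | intermediate
3 | (2R,3S)-2-(iodomethyl)-3-methyl-3-(4-methylpent-3-en-1-yl)oxirane | IC[C@@H]1O[C@@]1(C)CCC=C(C)C | intermediate
4 | (S)-linalool, (3S)-3,7-dimethylocta-1,6-dien-3-ol | C=C[C@@](C)(O)CCC=C(C)C | intermediate
5 | triethyl{[(3S)-3,7-dimethylocta-1,6-dien-3-yl]oxy}silane | C=C[C@@](C)(O[Si](CC)(CC)CC)CCC=C(C)C | intermediate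
6 | (6S)-2,6-dimethyl-6-[(triethylsilyl)oxy]oct-7-ene-2,3-diol (C3 epimers) | C=C[C@@](C)(O[Si](CC)(CC)CC)CCC(O)C(C)(C)O | intermediate
7 | (4S)-4-methyl-4-[(triethylsilyl)oxy]hex-5-enal | C=C[C@@](C)(O[Si](CC)(CC)CC)CCC=O | intermediate
8 | 2-(triphenylphosphoranylidene)propanal | CC(C=O)=P(c1ccccc1)(c1ccccc1)c1ccccc1 | starting material
9 | (2E,6S)-2,6-dimethyl-6-[(triethylsilyl)oxy]octa-2,7-dienal | C=C[C@@](C)(O[Si](CC)(CC)CC)CC/C=C(\C)C=O | intermediate
10 | 3-hydroxy-3-methylbutan-2-one | CC(=O)C(C)(C)O | starting material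
11 | 3-methyl-3-[(trimethylsilyl)oxy]butan-2-one | CC(=O)C(C)(C)O[Si](C)(C)C | intermediate
12 | lithium 3-methyl-3-[(trimethylsilyl)oxy]but-1-en-2-olate (lithium enolate of 11) | C=C(O[Li])C(C)(C)O[Si](C)(C)C | intermediate
13 | (6E,10S)-5-hydroxy-2,6,10-trimethyl-10-[(triethylsilyl)oxy]-2-[(trimethylsilyl)oxy]dodeca-6,11-dien-3-one (C5 epimers) | C=C[C@@](C)(O[Si](CC)(CC)CC)CC/C=C(\C)C(O)CC(=O)C(C)(C)O[Si](C)(C)C | intermediate
14 | C5 methanesulfonate of 13 | C=C[C@@](C)(O[Si](CC)(CC)CC)CC/C=C(\C)C(OS(C)(=O)=O)CC(=O)C(C)(C)O[Si](C)(C)C | intermediate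
15 | (4E,6E,10S)-2,6,10-trimethyl-10-[(triethylsilyl)oxy]-2-[(trimethylsilyl)oxy]dodeca-4,6,11-trien-3-one | C=C[C@@](C)(O[Si](CC)(CC)CC)CC/C=C(C)/C=C/C(=O)C(C)(C)O[Si](C)(C)C | intermediate
16 | (6E,10S)-2,6,10-trimethyl-10-[(triethylsilyl)oxy]-2-[(trimethylsilyl)oxy]dodeca-6,11-dien-3-one | C=C[C@@](C)(O[Si](CC)(CC)CC)CC/C=C(\C)CCC(=O)C(C)(C)O[Si](C)(C)C | intermediate
17 | (3S,6E,10S)-2,6,10-trimethyl-10-[(triethylsilyl)oxy]-2-[(trimethylsilyl)oxy]dodeca-6,11-dien-3-ol | C=C[C@@](C)(O[Si](CC)(CC)CC)CC/C=C(\C)CC[C@H](O)C(C)(C)O[Si](C)(C)C | intermediate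
18 | (3S,6E,10S)-2,6,10-trimethyl-10-[(triethylsilyl)oxy]-2-[(trimethylsilyl)oxy]dodeca-6,11-dien-3-yl methanesulfonate | C=C[C@@](C)(O[Si](CC)(CC)CC)CC/C=C(\C)CC[C@H](OS(C)(=O)=O)C(C)(C)O[Si](C)(C)C | intermediate
19 | (3S,6E,10S)-2-hydroxy-2,6,10-trimethyl-10-[(triethylsilyl)oxy]dodeca-6,11-dien-3-yl methanesulfonate | C=C[C@@](C)(O[Si](CC)(CC)CC)CC/C=C(\C)CC[C@H](OS(C)(=O)=O)C(C)(C)O | intermediate
20 | triethyl{[(3S,6E)-9-[(2R)-3,3-dimethyloxiran-2-yl]-3,7-dimethylnona-1,6-dien-3-yl]oxy}silane | C=C[C@@](C)(O[Si](CC)(CC)CC)CC/C=C(\C)CC[C@H]1OC1(C)C | intermediate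
21 | (3S,6E,10S)-3-bromo-2,6,10-trimethyl-10-[(triethylsilyl)oxy]dodeca-6,11-dien-2-ol | C=C[C@@](C)(O[Si](CC)(CC)CC)CC/C=C(\C)CC[C@H](Br)C(C)(C)O | intermediate
22 | triethyl{[(3S,6R)-6-bromo-6-[(2S,5S)-5-bromo-2,6,6-trimethyloxan-2-yl]-3-methylhex-1-en-3-yl]oxy}silane | C=C[C@@](C)(O[Si](CC)(CC)CC)CC[C@@H](Br)[C@]1(C)CC[C@H](Br)C(C)(C)O1 | intermediate
23 | (3S,6R)-6-bromo-6-[(2S,5S)-5-bromo-2,6,6-trimethyloxan-2-yl]-3-methylhex-1-en-3-ol | C=C[C@@](C)(O)CC[C@@H](Br)[C@]1(C)CC[C@H](Br)C(C)(C)O1 | target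

**Summary**
Total step count: 16. Longest linear sequence: 15 steps (steps 1–7 and 9–16 from geraniol; step 8 is a one-step side branch).

**Steps most likely to fail, with fallbacks**

Step 15 (facial selectivity of the bromoetherification). Roughly half of the cyclised material is expected to be the wrong C6/C7 diastereomer. The fallback sets out from epoxide 20 and comes back at 22, making both C–Br bonds by stereospecific epoxide opening. Shi epoxidation of the 6,7-alkene of 20 uses the L-fructose-derived ketone (1,2:4,5-di-O-isopropylidene-L-erythro-2,3-hexodiulo-2,6-pyranose) with Oxone (2KHSO5·KHSO4·K2SO4) in K2CO3 buffer. This gives triethyl{[(3S)-5-[(2S,3S)-3-{2-[(2R)-3,3-dimethyloxiran-2-yl]ethyl}-3-methyloxiran-2-yl]-3-methylpent-1-en-3-yl]oxy}silane F5. Excess Li2NiBr4 opens both epoxides at their secondary carbons with inversion to give (3S,6R,7S,10S)-6,10-dibromo-3,7,11-trimethyl-3-[(triethylsilyl)oxy]dodec-1-ene-7,11-diol F6. Activation of one tertiary hydroxyl (Tf2O, 2,6-di-tert-butyl-4-methylpyridine, CH2Cl2, −78 °C) then ionises it with participation of the neighbouring bromine. The other tertiary hydroxyl opens the bromiranium ion at its tertiary carbon, so C7 is retained by double inversion and 22 forms as a single diastereomer. This closing step is mechanistically sound but has little direct precedent.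

Step 14 (regiochemistry of the bromide opening). Attack at the tertiary carbon or rearrangement to a ketone could compete. The fallback sets out from 20 and comes back at 21 by using the opposite regiochemistry on purpose. MgBr2·OEt2 (Et2O, −20 °C) opens 20 at the tertiary carbon, leaving the C10–O bond intact, to give (3R,6E,10S)-2-bromo-2,6,10-trimethyl-10-[(triethylsilyl)oxy]dodeca-6,11-dien-3-ol F3. Tf2O and 2,6-lutidine (CH2Cl2, −78 °C) convert it into (3R,6E,10S)-2-bromo-2,6,10-trimethyl-10-[(triethylsilyl)oxy]dodeca-6,11-dien-3-yl trifluoromethanesulfonate F4. F4 ionises with backside participation of bromine (inversion at C10), and aqueous NaHCO3/THF opens the bromiranium ion at the tertiary carbon. This stereospecific 1,2-bromine shift delivers 21 with the (10S) bromide.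

Step 11 (1,4- versus 1,6-reduction of the dienone). Hydride delivery to C6 or over-reduction would scramble the C6=C7 alkene. The fallback sets out from enal 9 and comes back at 16, forming the same C8–C9 bond by enolate alkylation so that no dienone is made. Luche reduction (NaBH4, CeCl3·7H2O, MeOH, 0 °C) gives (2E,6S)-2,6-dimethyl-6-[(triethylsilyl)oxy]octa-2,7-dien-1-ol F1. Appel bromination (CBr4, PPh3, CH2Cl2, 0 °C) gives triethyl{[(3S,6E)-8-bromo-3,7-dimethylocta-1,6-dien-3-yl]oxy}silane F2. C-alkylation of lithium enolate 12 with F2 (THF/DMPU, −78 to −20 °C) gives 16 directly.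

**Further compounds**
F1 | step 11 | (2E,6S)-2,6-dimethyl-6-[(triethylsilyl)oxy]octa-2,7-dien-1-ol | C=C[C@@](C)(O[Si](CC)(CC)CC)CC/C=C(\C)CO
F2 | step 11 | triethyl{[(3S,6E)-8-bromo-3,7-dimethylocta-1,6-dien-3-yl]oxy}silane | C=C[C@@](C)(O[Si](CC)(CC)CC)CC/C=C(\C)CBr
F3 | step 14 | (3R,6E,10S)-2-bromo-2,6,10-trimethyl-10-[(triethylsilyl)oxy]dodeca-6,11-dien-3-ol | C=C[C@@](C)(O[Si](CC)(CC)CC)CC/C=C(\C)CC[C@@H](O)C(C)(C)Br
F4 | step 14 | (3R,6E,10S)-2-bromo-2,6,10-trimethyl-10-[(triethylsilyl)oxy]dodeca-6,11-dien-3-yl trifluoromethanesulfonate | C=C[C@@](C)(O[Si](CC)(CC)CC)CC/C=C(\C)CC[C@@H](OS(=O)(=O)C(F)(F)F)C(C)(C)Br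
F5 | step 15 | triethyl{[(3S)-5-[(2S,3S)-3-{2-[(2R)-3,3-dimethyloxiran-2-yl]ethyl}-3-methyloxiran-2-yl]-3-methylpent-1-en-3-yl]oxy}silane | C=C[C@@](C)(O[Si](CC)(CC)CC)CC[C@@H]1O[C@@]1(C)CC[C@H]2OC2(C)C
F6 | step 15 | (3S,6R,7S,10S)-6,10-dibromo-3,7,11-trimethyl-3-[(triethylsilyl)oxy]dodec-1-ene-7,11-diol | C=C[C@@](C)(O[Si](CC)(CC)CC)CC[C@@H](Br)[C@@](C)(O)CC[C@H](Br)C(C)(C)O
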